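**Retrosynthetic overview**

1. Target 31 ⇒ chroman-5,8-diol 29: the quinone and the C3=C4 double bond are late oxidations (DDQ).
2. 29 ⇒ cyclobutenone 26 (key step). The methoxyquinone ring, C5(=O)–C6(OMe)=C7(H)–C8(=O) closed through C4a=C8a with the pyran oxygen O1 on C8a, is split into a four-carbon squarate unit (C5–C8) and the enol-ether double bond C4a=C8a of a 3,4-dihydro-2H-pyran; thermal 4π opening and 6π closure form C8–C8a.
3. 26 ⇒ vinyl bromide 21 + methyl semisquarate 24; 21 ⇒ dihydropyran 19 ⇒ alkynol 18 (endo cycloisomerisation); C2 comes from Sharpless epoxidation of allylic alcohol 13 and hydride opening.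
4. 13 ⇒ vinylcyclohexene 8 + (Z)-3-iodobut-2-en-1-ol 11 (B-alkyl Suzuki); 8 ⇒ keto-aldehyde 7 (McMurry) ⇒ acid 3, made from geranyl propionate 1 by an enantioselective Ireland–Claisen rearrangement that sets C1' and C2' together.
5. Order of ring formation: cyclohexene (step 4), dihydropyran (step 10), benzenoid ring (step 15).

Key step: step 15

Locants: chromene numbering (O1, C2–C4, C4a, C5–C8, C8a) for the bicyclic core; C1'–C6' for the cyclohexene ring, C1' being the quaternary carbon.

Assumption (step 1): the (4R,5R)-diazaborolidine bromide is taken as the enantiomer that leads to (2R,3S)-3; if the sense of induction is the opposite, the (4S,5S)-reagent is used and nothing else changes.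

**Route**

Step 1
Reactants: 1 geranyl propionate [(2E)-3,7-dimethylocta-2,6-dien-1-yl propanoate]
Product: 3 (2R,3S)-3-ethenyl-2,3,7-trimethyloct-6-enoic acid, via boron ketene acetal 2 (not isolated)
Conditions: (4R,5R)-2-bromo-4,5-diphenyl-1,3-bis{[3,5-bis(trifluoromethyl)phenyl]sulfonyl}-1,3,2-diazaborolidine (1.2 equiv), i-Pr2NEt, CH2Cl2, −78 °C; then −20 °C → 4 °C; aq work-up
Reagents that add atoms: none
Why: Enantioselective boron-mediated Ireland–Claisen rearrangement: soft enolisation gives ketene acetal 2 with methyl cis to O–B, which rearranges through a chair with the homoprenyl chain equatorial, so C2 and C3 are set together (relative configuration from the enolate and E-alkene geometries, absolute configuration from the C2-symmetric sulfonamide ligand on boron).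

Step 2
Reactants: 3 (2R,3S)-3-ethenyl-2,3,7-trimethyloct-6-enoic acid
Product: 5 (3R,4S)-4-ethenyl-3,4,8-trimethylnon-7-en-2-one, via dilithium gem-diolate 4 (not isolated)
Conditions: MeLi (3 equiv), Et2O, 0 °C → rt; inverse quench into cold aq HCl
Reagents that add atoms: methyllithium, [Li]C
Why: Methyl ketone synthesis from a carboxylic acid: MeLi adds to the lithium carboxylate to give the stable gem-diolate 4, which releases the ketone only on quench, so over-addition and epimerisation of the α-stereocentre are avoided.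

Step 3
Reactants: 5 (3R,4S)-4-ethenyl-3,4,8-trimethylnon-7-en-2-one
Product: 7 (4S,5R)-4-ethenyl-4,5-dimethyl-6-oxoheptanal, via ozonide 6 (not isolated)
Conditions: O3, CH2Cl2, −78 °C (Sudan Red 7B end-point); then Me2S, −78 °C → rt
Reagents that add atoms: ozone, [O-][O+]=O
Why: Chemoselective ozonolysis: the electron-rich trisubstituted alkene should react with ozone well before the hindered monosubstituted vinyl group (dye end-point), and reduction of ozonide 6 releases the aldehyde without touching either stereocentre.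

Step 4
Reactants: 7 (4S,5R)-4-ethenyl-4,5-dimethyl-6-oxoheptanal
Product: 8 (5S,6S)-5-ethenyl-1,5,6-trimethylcyclohex-1-ene
Conditions: TiCl3(DME)1.5, Zn(Cu), DME, reflux; 7 added slowly by syringe pump
Reagents that add atoms: none
Why: Intramolecular McMurry coupling: low-valent titanium joins the two carbonyl carbons of the 1,6-keto-aldehyde reductively with loss of both oxygens, closing the six-membered ring as the trisubstituted alkene C3'=C4' and leaving the vinyl group and both stereocentres untouched.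

Step 5
Reactants: 9 but-2-yn-1-ol
Product: 11 (2Z)-3-iodobut-2-en-1-ol, via alkenylaluminate 10 (not isolated)
Conditions: NaAlH2(OCH2CH2OMe)2, Et2O, 0 °C → rt; then I2, THF, −78 °C
Reagents that add atoms: iodine, II
Why: Hydroxyl-directed trans-hydroalumination of the propargylic alcohol places aluminium on C3 in the five-membered aluminate 10, and iodinolysis with retention gives the Z-vinyl iodide.

Step 6
Reactants: 8 (5S,6S)-5-ethenyl-1,5,6-trimethylcyclohex-1-ene; 11 (2Z)-3-iodobut-2-en-1-ol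
Product: 13 (2Z)-3-methyl-5-[(1S,2R)-1,2,3-trimethylcyclohex-3-en-1-yl]pent-2-en-1-ol, via alkylborane 12 (not isolated)
Conditions: 9-BBN, THF, rt; then 11, PdCl2(dppf) (5 mol%), AsPh3, Cs2CO3, DMF–THF–H2O, rt
Reagents that add atoms: none
Why: Hydroboration with 9-BBN is anti-Markovnikov and touches only the monosubstituted alkene, and B-alkyl Suzuki–Miyaura coupling on zerovalent palladium joins the primary alkyl group to the vinyl iodide with retention of the Z geometry.

Step 7
Reactants: 13 (2Z)-3-methyl-5-[(1S,2R)-1,2,3-trimethylcyclohex-3-en-1-yl]pent-2-en-1-ol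
Product: 14 [(2R,3S)-3-methyl-3-{2-[(1S,2R)-1,2,3-trimethylcyclohex-3-en-1-yl]ethyl}oxiran-2-yl]methanol
Conditions: Ti(Oi-Pr)4 (10 mol%), D-(−)-diethyl tartrate (12 mol%), t-BuOOH, 4 Å MS, CH2Cl2, −20 °C
Reagents that add atoms: tert-butyl hydroperoxide, CC(C)(C)OO
Why: Katsuki–Sharpless asymmetric epoxidation: with D-(−)-diethyl tartrate the titanium-bound peroxide is delivered to the alkene face that gives the (2R,3S)-epoxide (reagent control; the tertiary carbon, the future C2, is set here), and the ring alkene, which has no allylic hydroxyl, is left alone.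

Step 8
Reactants: 14 [(2R,3S)-3-methyl-3-{2-[(1S,2R)-1,2,3-trimethylcyclohex-3-en-1-yl]ethyl}oxiran-2-yl]methanol
Product: 16 trimethyl(3-{(2R,3S)-3-methyl-3-[2-((1S,2R)-1,2,3-trimethylcyclohex-3-en-1-yl)ethyl]oxiran-2-yl}prop-1-yn-1-yl)silane, via epoxy triflate 15 (not isolated)
Conditions: Tf2O, 2,6-lutidine, CH2Cl2, −78 °C; then Me3SiC≡CLi, THF–DMPU, −78 °C
Reagents that add atoms: lithium (trimethylsilyl)acetylide, [Li]C#C[Si](C)(C)C
Why: SN2 alkylation of an acetylide: the primary epoxy triflate 15 is displaced at −78 °C far faster than the trisubstituted epoxide is opened, so the two alkyne carbons (the future pyran C5 and C6) are attached and both epoxide stereocentres are kept.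

Step 9
Reactants: 16 trimethyl(3-{(2R,3S)-3-methyl-3-[2-((1S,2R)-1,2,3-trimethylcyclohex-3-en-1-yl)ethyl]oxiran-2-yl}prop-1-yn-1-yl)silane
Product: 18 (3R)-3-methyl-1-[(1S,2R)-1,2,3-trimethylcyclohex-3-en-1-yl]hept-6-yn-3-ol, via silylalkynol 17 (not isolated)
Conditions: LiEt3BH, THF, 0 °C → rt; then MeOH, K2CO3, rt
Reagents that add atoms: none
Why: Regioselective hydride opening of an epoxide: LiEt3BH attacks the less substituted epoxide carbon in an SN2 reaction, so the C–O bond and the configuration of the tertiary carbon are kept, and methanolic carbonate then cleaves the alkynyl C–Si bond.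

Step 10
Reactants: 18 (3R)-3-methyl-1-[(1S,2R)-1,2,3-trimethylcyclohex-3-en-1-yl]hept-6-yn-3-ol
Product: 19 (2R)-2-methyl-2-{2-[(1S,2R)-1,2,3-trimethylcyclohex-3-en-1-yl]ethyl}-3,4-dihydro-2H-pyran
Conditions: W(CO)6 (25 mol%), Et3N, THF, hν (350 nm), 60 °C
Reagents that add atoms: none
Why: Tungsten-catalysed endo cycloisomerisation of a bis-homopropargylic alcohol: the terminal alkyne is turned on W(CO)5 into a vinylidene whose metal-bound carbon is attacked by the tertiary hydroxyl (6-endo closure), and protonolysis gives the cyclic enol ether with C2 unchanged.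

Step 11
Reactants: 19 (2R)-2-methyl-2-{2-[(1S,2R)-1,2,3-trimethylcyclohex-3-en-1-yl]ethyl}-3,4-dihydro-2H-pyran
Product: 21 (2S)-5-bromo-2-methyl-2-{2-[(1S,2R)-1,2,3-trimethylcyclohex-3-en-1-yl]ethyl}-3,4-dihydro-2H-pyran, via dibromide 20 (not isolated)
Conditions: Br2 (1.0 equiv, slow addition), CH2Cl2, −78 °C; then Et3N, −78 °C → rt
Reagents that add atoms: bromine, BrBr
Why: Bromination–dehydrobromination of an enol ether: bromine should add to the electron-rich enol ether faster than to the trialkyl alkene at −78 °C, and Et3N removes HBr from dibromide 20 through the oxocarbenium ion, which leaves bromine on C5.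

Step 12
Reactants: 22 dimethyl squarate (3,4-dimethoxycyclobut-3-ene-1,2-dione)
Product: 23 4-hydroxy-2,3-dimethoxycyclobut-2-en-1-one (racemic)
Conditions: LiAlH(Ot-Bu)3, THF, −78 °C
Reagents that add atoms: none
Why: Carbonyl 1,2-reduction: the bulky alkoxyaluminium hydride reduces one of the two equivalent ketone carbonyls of the squarate and stops at the hydroxycyclobutenone.

Step 13
Reactants: 23 4-hydroxy-2,3-dimethoxycyclobut-2-en-1-one
Product: 24 3-methoxycyclobut-3-ene-1,2-dione (methyl semisquarate)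
Conditions: conc. aq HCl (cat.), CH2Cl2, rt
Reagents that add atoms: water, O
Why: Acid-catalysed allylic transposition with hydrolysis of a vinylogous ester: ionisation of the hydroxyl gives a methoxy-stabilised cyclobutenyl cation, water adds at the distal methoxy-bearing carbon and methanol is lost to give the enedione.

Step 14
Reactants: 21 (2S)-5-bromo-2-methyl-2-{2-[(1S,2R)-1,2,3-trimethylcyclohex-3-en-1-yl]ethyl}-3,4-dihydro-2H-pyran; 24 3-methoxycyclobut-3-ene-1,2-dione
Product: 26 4-hydroxy-3-methoxy-4-[(2S)-2-methyl-2-{2-[(1S,2R)-1,2,3-trimethylcyclohex-3-en-1-yl]ethyl}-3,4-dihydro-2H-pyran-5-yl]cyclobut-2-en-1-one (both epimers at the carbinol carbon), via vinyllithium 25 (not isolated)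
Conditions: t-BuLi (2 equiv), THF, −78 °C; then cannulation into 24, THF, −78 °C; aq NH4Cl
Reagents that add atoms: none
Why: Bromine–lithium exchange and 1,2-addition: vinyllithium 25 adds to the carbonyl next to the methoxy-bearing carbon (C2 of 24), because the other carbonyl is deactivated as a vinylogous ester, which fixes OMe next to the carbinol carbon; the new carbinol centre forms without control and disappears in step 15.

Step 15
Reactants: 26 4-hydroxy-3-methoxy-4-[(2S)-2-methyl-2-{2-[(1S,2R)-1,2,3-trimethylcyclohex-3-en-1-yl]ethyl}-3,4-dihydro-2H-pyran-5-yl]cyclobut-2-en-1-one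
Product: 29 (2S)-6-methoxy-2-methyl-2-{2-[(1S,2R)-1,2,3-trimethylcyclohex-3-en-1-yl]ethyl}-3,4-dihydro-2H-chromene-5,8-diol, via dienylketene 27 (not isolated), via cyclohexadienone 28 (not isolated)
Conditions: degassed p-xylene, 138 °C, Ar
Reagents that add atoms: none
Why: Heating opens the C1–C4 bond of the cyclobutenone in a conrotatory 4π electrocyclic reaction; the C4 hydroxyl, the stronger donor, rotates outward, so the dihydropyranyl group turns inward and dienylketene 27 forms with its ketene carbon next to the enol-ether carbon C6 of the pyran. Thermal disrotatory 6π electrocyclisation then joins the ketene carbon to that carbon (C8–C8a in chromene numbering) and closes the six-membered carbocycle as dienone 28, which enolises to the aromatic hydroquinone 29. The closest known reaction is the thermal ring expansion of 4-alkenyl- and 4-aryl-4-hydroxycyclobutenones to hydroquinones (Moore rearrangement). No stereocentre is formed: the carbinol centre of 26 becomes the sp2 carbon C5 and the C8a–H of 28 is lost on enolisation, while C2, C1' and C2' are remote spectators. The step needs inward rotation of the alkenyl group, which the outward preference of the hydroxyl secures, and the correct placement of the methoxy group, which is already built into 26: the four squarate carbons become C5, C6 (OMe), C7 and C8 and the enol-ether carbons become C4a and C8a, so OMe can only end up next to the carbonyl attached to C4a. The electron-rich enol-ether terminus should also make closure onto the ketene faster than capture of the ketene by its own hydroxyl.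

Step 16
Reactants: 29 (2S)-6-methoxy-2-methyl-2-{2-[(1S,2R)-1,2,3-trimethylcyclohex-3-en-1-yl]ethyl}-3,4-dihydro-2H-chromene-5,8-diol
Product: 31 (2S)-6-methoxy-2-methyl-2-{2-[(1S,2R)-1,2,3-trimethylcyclohex-3-en-1-yl]ethyl}-2H-chromene-5,8-dione, via chromanquinone 30 (not isolated)
Conditions: DDQ (2.5 equiv), 1,4-dioxane, rt → reflux
Reagents that add atoms: none
Why: Quinone dehydrogenation with DDQ: the hydroquinone is first oxidised to quinone 30, DDQ then abstracts hydride from C4 (the cation is stabilised through C4a=C8a by O1, as in the dehydrogenation of dihydropyrano-fused quinones) and loss of the C3 proton gives the 2H-chromene without touching C2.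

**Compound list**

1 | geranyl propionate, (2E)-3,7-dimethylocta-2,6-dien-1-yl propanoate | CCC(=O)OC/C=C(\C)CCC=C(C)C | starting material
2 | boron ketene acetal of 1 (methyl cis to O–B; boron carries the (4R,5R)-4,5-diphenyl-1,3-bis{[3,5-bis(trifluoromethyl)phenyl]sulfonyl}-1,3,2-diazaborolidine ring) | C/C=C(\OB1N(S(=O)(=O)c2cc(cc(c2)C(F)(F)F)C(F)(F)F)[C@H](c2ccccc2)[C@@H](c2ccccc2)N1S(=O)(=O)c1cc(cc(c1)C(F)(F)F)C(F)(F)F)OC/C=C(\C)CCC=C(C)C | intermediate (not isolated)
3 | (2R,3S)-3-ethenyl-2,3,7-trimethyloct-6-enoic acid | C=C[C@](C)(CCC=C(C)C)[C@@H](C)C(=O)O | intermediate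
4 | dilithium (3R,4S)-4-ethenyl-3,4,8-trimethylnon-7-ene-2,2-bis(olate) | C=C[C@](C)(CCC=C(C)C)[C@@H](C)C(C)(O[Li])O[Li] | intermediate (not isolated)
5 | (3R,4S)-4-ethenyl-3,4,8-trimethylnon-7-en-2-one | C=C[C@](C)(CCC=C(C)C)[C@@H](C)C(C)=O | intermediate
6 | (3R,4S)-4-[2-(5,5-dimethyl-1,2,4-trioxolan-3-yl)ethyl]-3,4-dimethylhex-5-en-2-one (ozonide) | C=C[C@](C)(CCC1OOC(C)(C)O1)[C@@H](C)C(C)=O | intermediate (not isolated)
7 | (4S,5R)-4-ethenyl-4,5-dimethyl-6-oxoheptanal | C=C[C@](C)(CCC=O)[C@@H](C)C(C)=O | intermediate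
8 | (5S,6S)-5-ethenyl-1,5,6-trimethylcyclohex-1-ene | C=C[C@]1(C)CCC=C(C)[C@@H]1C | intermediate
9 | but-2-yn-1-ol | CC#CCO | starting material
10 | sodium 2,2-bis(2-methoxyethoxy)-3-methyl-2,5-dihydro-1,2-oxaluminol-2-uide (cyclic alkenylaluminate) | CC1=CCO[Al-]1(OCCOC)OCCOC.[Na+] | intermediate (not isolated)
11 | (2Z)-3-iodobut-2-en-1-ol | OC/C=C(/C)I | intermediate
12 | 9-[2-(1,2,3-trimethylcyclohex-3-en-1-yl)ethyl]-9-borabicyclo[3.3.1]nonane, ring stereocentres as in 8 | C1CC2CCCC(C1)B2CC[C@]1(C)CCC=C(C)[C@@H]1C | intermediate (not isolated)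
13 | (2Z)-3-methyl-5-[(1S,2R)-1,2,3-trimethylcyclohex-3-en-1-yl]pent-2-en-1-ol | OC/C=C(/C)CC[C@]1(C)CCC=C(C)[C@@H]1C | intermediate
14 | [(2R,3S)-3-methyl-3-{2-[(1S,2R)-1,2,3-trimethylcyclohex-3-en-1-yl]ethyl}oxiran-2-yl]methanol | OC[C@H]1O[C@@]1(C)CC[C@]2(C)CCC=C(C)[C@@H]2C | intermediate
15 | [(2R,3S)-3-methyl-3-{2-[(1S,2R)-1,2,3-trimethylcyclohex-3-en-1-yl]ethyl}oxiran-2-yl]methyl trifluoromethanesulfonate | FC(F)(F)S(=O)(=O)OC[C@H]1O[C@@]1(C)CC[C@]2(C)CCC=C(C)[C@@H]2C | intermediate (not isolated)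
16 | trimethyl(3-{(2R,3S)-3-methyl-3-[2-((1S,2R)-1,2,3-trimethylcyclohex-3-en-1-yl)ethyl]oxiran-2-yl}prop-1-yn-1-yl)silane | C[Si](C)(C)C#CC[C@H]1O[C@@]1(C)CC[C@]2(C)CCC=C(C)[C@@H]2C | intermediate
17 | (3S)-3-methyl-1-[(1S,2R)-1,2,3-trimethylcyclohex-3-en-1-yl]-7-(trimethylsilyl)hept-6-yn-3-ol | C[Si](C)(C)C#CCC[C@@](C)(O)CC[C@]1(C)CCC=C(C)[C@@H]1C | intermediate (not isolated)
18 | (3R)-3-methyl-1-[(1S,2R)-1,2,3-trimethylcyclohex-3-en-1-yl]hept-6-yn-3-ol | C#CCC[C@@](C)(O)CC[C@]1(C)CCC=C(C)[C@@H]1C | intermediate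
19 | (2R)-2-methyl-2-{2-[(1S,2R)-1,2,3-trimethylcyclohex-3-en-1-yl]ethyl}-3,4-dihydro-2H-pyran | C1=CO[C@@](C)(CC[C@]2(C)CCC=C(C)[C@@H]2C)CC1 | intermediate
20 | (6S)-2,3-dibromo-6-methyl-6-{2-[(1S,2R)-1,2,3-trimethylcyclohex-3-en-1-yl]ethyl}oxane (2,3-trans; mixture at C2/C3) | BrC1CC[C@](C)(CC[C@]2(C)CCC=C(C)[C@@H]2C)OC1Br | intermediate (not isolated)
21 | (2S)-5-bromo-2-methyl-2-{2-[(1S,2R)-1,2,3-trimethylcyclohex-3-en-1-yl]ethyl}-3,4-dihydro-2H-pyran | BrC1=CO[C@@](C)(CC[C@]2(C)CCC=C(C)[C@@H]2C)CC1 | intermediate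
22 | dimethyl squarate, 3,4-dimethoxycyclobut-3-ene-1,2-dione | COC1=C(OC)C(=O)C1=O | starting material
23 | 4-hydroxy-2,3-dimethoxycyclobut-2-en-1-one (racemic) | COC1=C(OC)C(=O)C1O | intermediate
24 | 3-methoxycyclobut-3-ene-1,2-dione (methyl semisquarate) | COC1=CC(=O)C1=O | intermediate
25 | [(2R)-2-methyl-2-{2-[(1S,2R)-1,2,3-trimethylcyclohex-3-en-1-yl]ethyl}-3,4-dihydro-2H-pyran-5-yl]lithium | [Li]C1=CO[C@@](C)(CC[C@]2(C)CCC=C(C)[C@@H]2C)CC1 | intermediate (not isolated)
26 | 4-hydroxy-3-methoxy-4-[(2S)-2-methyl-2-{2-[(1S,2R)-1,2,3-trimethylcyclohex-3-en-1-yl]ethyl}-3,4-dihydro-2H-pyran-5-yl]cyclobut-2-en-1-one (both epimers at the carbinol carbon) | COC1=CC(=O)C1(O)C2=CO[C@@](C)(CC[C@]3(C)CCC=C(C)[C@@H]3C)CC2 | intermediate (key-step precursor)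
27 | (3Z)-4-hydroxy-3-methoxy-4-[(2S)-2-methyl-2-{2-[(1S,2R)-1,2,3-trimethylcyclohex-3-en-1-yl]ethyl}-3,4-dihydro-2H-pyran-5-yl]buta-1,3-dien-1-one (dienylketene) | O=C=C/C(OC)=C(/O)C1=CO[C@@](C)(CC[C@]2(C)CCC=C(C)[C@@H]2C)CC1 | intermediate (not isolated)
28 | (2S)-5-hydroxy-6-methoxy-2-methyl-2-{2-[(1S,2R)-1,2,3-trimethylcyclohex-3-en-1-yl]ethyl}-2,3,4,8a-tetrahydro-8H-chromen-8-one (C8a epimers) | COC1=CC(=O)C2O[C@@](C)(CC[C@]3(C)CCC=C(C)[C@@H]3C)CCC2=C1O | intermediate (not isolated)
29 | (2S)-6-methoxy-2-methyl-2-{2-[(1S,2R)-1,2,3-trimethylcyclohex-3-en-1-yl]ethyl}-3,4-dihydro-2H-chromene-5,8-diol | COc1cc(O)c2c(c1O)CC[C@](C)(CC[C@]3(C)CCC=C(C)[C@@H]3C)O2 | intermediate (key-step product)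
30 | (2S)-6-methoxy-2-methyl-2-{2-[(1S,2R)-1,2,3-trimethylcyclohex-3-en-1-yl]ethyl}-3,4-dihydro-2H-chromene-5,8-dione | COC1=CC(=O)C2=C(CC[C@](C)(CC[C@]3(C)CCC=C(C)[C@@H]3C)O2)C1=O | intermediate (not isolated)
31 | (2S)-6-methoxy-2-methyl-2-{2-[(1S,2R)-1,2,3-trimethylcyclohex-3-en-1-yl]ethyl}-2H-chromene-5,8-dione | COC1=CC(=O)C2=C(C=C[C@](C)(CC[C@]3(C)CCC=C(C)[C@@H]3C)O2)C1=O | target

**Step count and risks**

Total step count: 16 (steps 5, 12 and 13 make the two small building blocks).
Longest linear sequence: 13 steps (1–4, 6–11, 14–16).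

The three steps most likely to fail (R below stands for the 2-[(1S,2R)-1,2,3-trimethylcyclohex-3-en-1-yl]ethyl group):

1. Step 11. Chemoselectivity may be lost: bromine may also add to the trisubstituted ring alkene, or the HBr released may add to or hydrolyse the enol ether before elimination is complete. Fallback, setting out from 18 and coming back at 21: the halogen is introduced at the lactone stage, where the only reactive alkene towards a positive bromine source is a silyl ketene acetal. The terminal alkyne of 18 is hydrated in the anti-Markovnikov sense by hydroboration with (c-C6H11)2BH and oxidation with NaBO3, which should give the lactol 6-methyl-6-R-oxan-2-ol F1. Ag2CO3 on Celite in refluxing benzene oxidises F1 to the δ-lactone 6-methyl-6-R-oxan-2-one F2. LiN(i-Pr)2 with Me3SiCl converts F2 into the silyl ketene acetal 2-methyl-2-R-6-(trimethylsilyloxy)-3,4-dihydro-2H-pyran F3, which NBS at −78 °C should brominate to the α-bromolactone 3-bromo-6-methyl-6-R-oxan-2-one F4. i-Bu2AlH at −78 °C reduces F4 to the bromolactol 3-bromo-6-methyl-6-R-oxan-2-ol F5, and MsCl/Et3N dehydrates F5 through the anomeric mesylate to 21.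

2. Step 16. The second oxidation may stall, because hydride abstraction from C4 of the electron-poor quinone is slow, and forcing conditions may bring allylic oxidation of the cyclohexene. Fallback, setting out from 29 and coming back at 31: the dehydrogenation is done on an electron-rich ring. MeI and K2CO3 in acetone convert 29 into the trimethyl ether (2S)-5,6,8-trimethoxy-2-methyl-2-R-3,4-dihydro-2H-chromene F6. DDQ in refluxing benzene dehydrogenates this alkoxychroman (hydride loss from C4 assisted by the 5-methoxy group and O1) to (2S)-5,6,8-trimethoxy-2-methyl-2-R-2H-chromene F7. (NH4)2Ce(NO3)6 in MeCN–H2O at 0 °C then removes the para pair of methyl groups oxidatively to give quinone 31.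

3. Step 15. The dienylketene may be captured by its own hydroxyl (lactonisation to a furanone), or the acid-sensitive carbinol next to the enol ether may ionise before ring opening. Fallback, setting out from 26 and coming back at 29: the hydroxyl is blocked before heating. Et3SiOTf and 2,6-lutidine convert 26 into the silyl ether 3-methoxy-4-[(2S)-2-methyl-2-R-3,4-dihydro-2H-pyran-5-yl]-4-(triethylsilyloxy)cyclobut-2-en-1-one F8. Thermolysis of F8 in p-xylene should follow the same 4π/6π course, now without a free hydroxyl on the ketene, and give the mono-silyl hydroquinone (2S)-6-methoxy-2-methyl-2-R-5-(triethylsilyloxy)-3,4-dihydro-2H-chromen-8-ol F9. n-Bu4NF in THF removes the silyl group to give 29.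

Further compounds
F1 | step 11 | 6-methyl-6-{2-[(1S,2R)-1,2,3-trimethylcyclohex-3-en-1-yl]ethyl}oxan-2-ol (quaternary carbon as in 18; both anomers) | OC1CCC[C@](C)(CC[C@]2(C)CCC=C(C)[C@@H]2C)O1
F2 | step 11 | 6-methyl-6-{2-[(1S,2R)-1,2,3-trimethylcyclohex-3-en-1-yl]ethyl}oxan-2-one (quaternary carbon as in 18) | O=C1CCC[C@](C)(CC[C@]2(C)CCC=C(C)[C@@H]2C)O1
F3 | step 11 | 2-methyl-2-{2-[(1S,2R)-1,2,3-trimethylcyclohex-3-en-1-yl]ethyl}-6-(trimethylsilyloxy)-3,4-dihydro-2H-pyran (quaternary carbon as in 18) | C[Si](C)(C)OC1=CCC[C@](C)(CC[C@]2(C)CCC=C(C)[C@@H]2C)O1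
F4 | step 11 | 3-bromo-6-methyl-6-{2-[(1S,2R)-1,2,3-trimethylcyclohex-3-en-1-yl]ethyl}oxan-2-one (quaternary carbon as in 18; C3 epimers) | O=C1C(Br)CC[C@](C)(CC[C@]2(C)CCC=C(C)[C@@H]2C)O1
F5 | step 11 | 3-bromo-6-methyl-6-{2-[(1S,2R)-1,2,3-trimethylcyclohex-3-en-1-yl]ethyl}oxan-2-ol (quaternary carbon as in 18; mixture at C2/C3) | OC1C(Br)CC[C@](C)(CC[C@]2(C)CCC=C(C)[C@@H]2C)O1
F6 | step 16 | (2S)-5,6,8-trimethoxy-2-methyl-2-{2-[(1S,2R)-1,2,3-trimethylcyclohex-3-en-1-yl]ethyl}-3,4-dihydro-2H-chromene | COc1cc(OC)c2c(c1OC)CC[C@](C)(CC[C@]3(C)CCC=C(C)[C@@H]3C)O2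
F7 | step 16 | (2S)-5,6,8-trimethoxy-2-methyl-2-{2-[(1S,2R)-1,2,3-trimethylcyclohex-3-en-1-yl]ethyl}-2H-chromene | COc1cc(OC)c2c(c1OC)C=C[C@](C)(CC[C@]3(C)CCC=C(C)[C@@H]3C)O2
F8 | step 15 | 3-methoxy-4-[(2S)-2-methyl-2-{2-[(1S,2R)-1,2,3-trimethylcyclohex-3-en-1-yl]ethyl}-3,4-dihydro-2H-pyran-5-yl]-4-(triethylsilyloxy)cyclobut-2-en-1-one (both epimers at the silyloxy carbon) | COC1=CC(=O)C1(O[Si](CC)(CC)CC)C2=CO[C@@](C)(CC[C@]3(C)CCC=C(C)[C@@H]3C)CC2
F9 | step 15 | (2S)-6-methoxy-2-methyl-2-{2-[(1S,2R)-1,2,3-trimethylcyclohex-3-en-1-yl]ethyl}-5-(triethylsilyloxy)-3,4-dihydro-2H-chromen-8-ol | COc1cc(O)c2c(c1O[Si](CC)(CC)CC)CC[C@](C)(CC[C@]3(C)CCC=C(C)[C@@H]3C)O2
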